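A direct plan would make ring A first: a benzyl-protected pyrogallol triether would be dibrominated to A1, both bromines exchanged for hydroxyl groups under Cu(acac)2 catalysis, and formylation and monobenzylation would give salicylaldehyde A2.
A2 would open the Darzens glycidic ester A3 of ring B through its phenol oxygen, oxidation would give α-keto ester A4, and a carbene-catalysed intramolecular benzoin reaction would close ring C to A5.
Loss of the ester group, dehydrogenation, 3-O-methylation and debenzylation would finish the flavone.
The first weak step would be the double hydroxylation of A1: the second exchange has to take place on an electron-rich, hindered bromophenoxide, and the resorcinol formed is sensitive to air.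
The second would be the opening of A3 by A2 without a promoter: the hydrogen-bonded, di-ortho-substituted phenol is a poor nucleophile, and the glycidate can open at the other carbon or rearrange.
The third would be the benzoin closure of A4: the formyl group is flanked by two substituents, and the enolisable α-aryloxy ketone can expel the ring A aryloxide.
The ester that is brought in and removed again and the two benzyl groups would add steps without adding complexity.

The route disconnects ring A instead of ring C, at C8–C8a and C4a–C5. It exploits the alternating pattern C5(OH)–C6(OMe)–C7(OH)–C8(OMe) of ring A, which is the oxidation pattern of methyl 2,4-dimethoxyacetoacetate: ester carbon C5, ketone carbon C7, methoxylated carbons C6 and C8. The other partner is a 2-methoxy-4-pyranone that already holds ring B, O1, C2 to C4 and the 3-methoxy group. In one anionic operation the keto ester dianion would displace the methoxy group at the future C8a and the pyranone carbon C4a would be acylated by the ester, which forms the complete flavone with both hydroxyl groups free. Protecting groups, aryl halide hydroxylation, epoxide opening, benzoin closure and late oxidation-state changes have no counterpart.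

Key step: step 5

Remark: the target has no stereocentre; the centres of 2, 5 and 9 are enolisable, would form as racemates or diastereomer mixtures and are left open, and compounds 1, 3 and 4 are taken as commercially available.

Step 1
Reactants: 1 methyl methoxyacetate (two molecules)
Product: 2 methyl 2,4-dimethoxy-3-oxobutanoate (racemic)
Conditions: NaH (0.55 equiv per ester), THF, 0 °C → reflux; aq HCl
Reagents that add atoms: none
Why: Claisen self-condensation of an α-alkoxy ester, driven by irreversible deprotonation of the β-keto ester formed; the new centre at C2 is enolisable, so 2 should be racemic.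

Step 2
Reactants: 3 methyl 4-methoxy-3-oxobutanoate; 4 methyl 2,4,5-trimethoxybenzoate
Product: 5 methyl 4-methoxy-3,5-dioxo-5-(2,4,5-trimethoxyphenyl)pentanoate (racemic, largely enolised)
Conditions: 3 (2.2 equiv), LiN(iPr)2 (4.4 equiv), THF, −78 → 0 °C; 4, 0 °C → rt; aq HCl
Reagents that add atoms: none
Why: γ-Acylation of a β-keto ester dianion by a non-enolisable aryl ester (Claisen-type acyl substitution), in which the more basic terminal carbanion attacks the ester and the excess dianion takes up the acidic proton of the 3,5-diketo ester; the methoxy-bearing carbon is enolised and carries no defined configuration.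

Step 3
Reactants: 5 methyl 4-methoxy-3,5-dioxo-5-(2,4,5-trimethoxyphenyl)pentanoate
Product: 6 4-hydroxy-5-methoxy-6-(2,4,5-trimethoxyphenyl)-2H-pyran-2-one
Conditions: DBU (1.2 equiv), toluene, reflux; aq HCl
Reagents that add atoms: none
Why: Base-induced lactonisation of a 3,5-diketo ester, in which the enol oxygen of the aryl ketone attacks the ester carbonyl (6-exo-trig) and loss of methanol gives the stabilised 4-hydroxy-2-pyranone.

Step 4
Reactants: 6 4-hydroxy-5-methoxy-6-(2,4,5-trimethoxyphenyl)-2H-pyran-2-one
Product: 8 2,5-dimethoxy-6-(2,4,5-trimethoxyphenyl)-4H-pyran-4-one, via hydroxypyrylium triflate 7 (not isolated)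
Conditions: MeOTf (1.1 equiv), CH2Cl2, 0 °C → rt; aq NaHCO3
Reagents that add atoms: methyl trifluoromethanesulfonate COS(=O)(=O)C(F)(F)F
Why: O-Methylation of a protomeric ambident hydroxypyranone by a hard methyl sulfonate, which should alkylate the neutral compound at the oxygen that carries no proton (the lactone carbonyl oxygen) to give salt 7, which is protected from a second methylation and loses its proton on work-up to give the 2-methoxy-4-pyranone.

Step 5
Reactants: 2 methyl 2,4-dimethoxy-3-oxobutanoate; 8 2,5-dimethoxy-6-(2,4,5-trimethoxyphenyl)-4H-pyran-4-one
Product: 10 5,7-dihydroxy-3,6,8-trimethoxy-2-(2,4,5-trimethoxyphenyl)-4H-chromen-4-one (5,7-dihydroxy-3,6,8,2',4',5'-hexamethoxyflavone), via pyranyl keto ester 9 (not isolated)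
Conditions: 2 (1.3 equiv), LiN(iPr)2 (2.7 equiv), THF, −78 → 0 °C; 8, −78 °C → rt; then 60 °C; aq HCl
Reagents that add atoms: none
Why: Proposed new method: the dilithium dienolate of 2 should attack through its terminal carbon at C2 of pyranone 8 (the future C8a), the β-carbon of a vinylogous carbonate, and loss of methoxide restores the pyranone and forms C8–C8a in 9; the methine of 9 between the ketone and the pyranone is then deprotonated to an extended enolate whose α-carbon (pyranone C3, the future C4a) attacks the ester in an intramolecular Claisen condensation that forms C4a–C5, and loss of methoxide and proton shifts give aromatic ring A. The closest known reactions are the terminal-carbon addition–elimination of β-keto ester dianions to β-alkoxy enones, the exchange of the 2-alkoxy group of 2-alkoxy-4-pyranones by nucleophiles and the base-induced Claisen cyclisation of polyketo esters to acylphloroglucinols. Ring A closes in a 6-exo-trig mode on the ester carbonyl, and aromatisation makes the closure irreversible. No stereocentre is set, because the two centres of 9 form without control and both become sp2 carbons. The step needs attack at C2 and not at C6 or the carbonyl carbon of 8, and Claisen instead of aldol closure: C2 carries the only leaving group and is less hindered than C6, which bears the twisted aryl group next to a donor methoxy group, the carbonyl group of a 4-pyranone is a doubly vinylogous ester, and an aldol closure on C4 would give a bridged ring because C4, C4a and C8a are contiguous atoms of the pyranone. The ester carbon thereby becomes C5–OH, the ketone carbon C7–OH and the two methoxylated carbons C6 and C8, so the 5,7-dihydroxy-6,8-dimethoxy pattern should arise without any protecting group.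

**Compound list**
1 | methyl methoxyacetate | COCC(=O)OC | starting material
2 | methyl 2,4-dimethoxy-3-oxobutanoate (racemic) | COCC(=O)C(OC)C(=O)OC | intermediate
3 | methyl 4-methoxy-3-oxobutanoate | COCC(=O)CC(=O)OC | starting material
4 | methyl 2,4,5-trimethoxybenzoate | COC(=O)c1cc(OC)c(OC)cc1OC | starting material
5 | methyl 4-methoxy-3,5-dioxo-5-(2,4,5-trimethoxyphenyl)pentanoate (racemic, largely enolised) | COC(=O)CC(=O)C(OC)C(=O)c1cc(OC)c(OC)cc1OC | intermediate
6 | 4-hydroxy-5-methoxy-6-(2,4,5-trimethoxyphenyl)-2H-pyran-2-one | COC1=C(c2cc(OC)c(OC)cc2OC)OC(=O)C=C1O | intermediate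
7 | 4-hydroxy-2,5-dimethoxy-6-(2,4,5-trimethoxyphenyl)pyrylium trifluoromethanesulfonate (not isolated) | COc1cc(O)c(OC)c(-c2cc(OC)c(OC)cc2OC)[o+]1.[O-]S(=O)(=O)C(F)(F)F | intermediate
8 | 2,5-dimethoxy-6-(2,4,5-trimethoxyphenyl)-4H-pyran-4-one | COC1=CC(=O)C(OC)=C(c2cc(OC)c(OC)cc2OC)O1 | intermediate
9 | methyl 2,4-dimethoxy-4-[5-methoxy-4-oxo-6-(2,4,5-trimethoxyphenyl)-4H-pyran-2-yl]-3-oxobutanoate (not isolated, present as lithium enolates, diastereomer mixture, centres left open) | COC(=O)C(OC)C(=O)C(OC)C1=CC(=O)C(OC)=C(c2cc(OC)c(OC)cc2OC)O1 | intermediate
10 | 5,7-dihydroxy-3,6,8,2',4',5'-hexamethoxyflavone | COc1cc(OC)c(-c2oc3c(OC)c(O)c(OC)c(O)c3c(=O)c2OC)cc1OC | target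

Total step count: 5. Longest linear sequence: 4 steps (steps 2 to 5); step 1 makes the second partner of step 5.

Steps most likely to fail:

Step 5 (Proposed new method). The dianion might add to the carbonyl carbon or to C6 of 8 with ring opening, or the Claisen closure might stall because the ester of 9 is held in a β-keto ester enolate. The fallback uses known reaction types, sets out from 2 and 8 and comes back at 10. Compound 2 would be silylated twice (Me3SiCl, Et3N; then LiN(iPr)2, Me3SiCl) to 1,2,4-trimethoxy-1,3-bis(trimethylsilyloxy)buta-1,3-diene F1. Me3SiOTf in CH2Cl2 at −78 °C would turn 8 into its 4-silyloxypyrylium ion, which F1 should attack with its terminal carbon in a vinylogous Mukaiyama-type addition. Loss of methoxytrimethylsilane and aqueous work-up would give 9, now isolated. Heating neutral 9 in o-dichlorobenzene at about 180 °C should expel methanol to give an acylketene, whose enol form closes ring A by 6π electrocyclisation onto C3 of the pyranone, as in the last stage of a Danheiser benzannulation, and tautomerisation would give 10.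

Step 4. Methylation might go to the 4-oxygen after proton transfer and give the isomeric 4-methoxy-2-pyranone, or run on to a dimethoxypyrylium salt. The fallback sets out from 5 and comes back at 8 without passing through 6 and 7: dehydrative cyclisation of the diketo ester with PPh3 and CCl4 in THF. The cyclic hemiketal formed by addition of the aryl ketone enol oxygen to the ester carbonyl would be dehydrated, so that the ester methoxy group is kept and water is lost instead of methanol. This fallback makes no new compound (F0).

Step 2. Acyl transfer to the electron-rich, ortho-substituted ester 4 might be slow, so that proton exchange with the product and self-condensation of the dianion prevail. The fallback sets out from 3 and comes back at 5. The dianion of 3 would undergo aldol addition to commercial 2,4,5-trimethoxybenzaldehyde, a much better electrophile, to give methyl 5-hydroxy-4-methoxy-3-oxo-5-(2,4,5-trimethoxyphenyl)pentanoate F2 as a diastereomer mixture. Oxidation of the benzylic alcohol with Dess–Martin periodinane in CH2Cl2 would give 5.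

**Further compounds**
F1 | step 5 | 1,2,4-trimethoxy-1,3-bis(trimethylsilyloxy)buta-1,3-diene (double bond geometry left open) | COC=C(O[Si](C)(C)C)C(OC)=C(OC)O[Si](C)(C)C
F0 | step 4 | none | none
F2 | step 2 | methyl 5-hydroxy-4-methoxy-3-oxo-5-(2,4,5-trimethoxyphenyl)pentanoate (diastereomer mixture, centres left open) | COC(=O)CC(=O)C(OC)C(O)c1cc(OC)c(OC)cc1OC
A1 | direct plan | 3-(benzyloxy)-1,5-dibromo-2,4-dimethoxybenzene | COc1c(Br)cc(Br)c(OC)c1OCc1ccccc1
A2 | direct plan | 2,4-bis(benzyloxy)-6-hydroxy-3,5-dimethoxybenzaldehyde | COc1c(O)c(C=O)c(OCc2ccccc2)c(OC)c1OCc1ccccc1
A3 | direct plan | allyl trans-3-(2,4,5-trimethoxyphenyl)oxirane-2-carboxylate (racemic) | C=CCOC(=O)[C@@H]1O[C@H]1c1cc(OC)c(OC)cc1OC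
A4 | direct plan | allyl 3-[3,5-bis(benzyloxy)-2-formyl-4,6-dimethoxyphenoxy]-2-oxo-3-(2,4,5-trimethoxyphenyl)propanoate (racemic) | C=CCOC(=O)C(=O)C(Oc1c(C=O)c(OCc2ccccc2)c(OC)c(OCc2ccccc2)c1OC)c1cc(OC)c(OC)cc1OC
A5 | direct plan | allyl (2R*,3R*)-5,7-bis(benzyloxy)-3-hydroxy-6,8-dimethoxy-4-oxo-2-(2,4,5-trimethoxyphenyl)chromane-3-carboxylate (racemic) | COc1cc(OC)c(cc1OC)[C@H]1Oc2c(OC)c(OCc3ccccc3)c(OC)c(OCc3ccccc3)c2C(=O)[C@@]1(O)C(=O)OCC=C
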